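(All runs were generated by integration with made-up constants; scatter was added.)

A drain time of 19.2 min, read off the last south-east reading, against a run of 50 min: that is what two chemists dispute here.

| flask | starting material | partner | capture agent | temperature | remark | time |
|---|---|---|---|---|---|---|
| south | 0.10 M (fed, over 50 min) | 1.1 equiv | 0.056 M | 70 °C | run made earlier |  |
| south-east | 0.10 M (fed, over 50 min) | 1.1 equiv | 0.16 M | 92 °C | run made earlier |  |
| gamma | 0.10 M | 1.10 equiv | 0.200 M | 100 °C | everything together at the start | 50 min |
| zeta | 0.10 M (fed, over 50 min) | 1.10 equiv | 0.100 M | 60 °C |  | 50 min |

| run | time / min | open intermediate / % | target / % |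
|---|---|---|---|
| south | 2.00 | 0 | 0 |
| south | 6.00 | 0.3 | 0.2 |
| south | 12.0 | 2.8 | 0 |
| south | 15.0 | 4.3 | 0.5 |
| south | 25.0 | 9.6 | 1.3 |
| south | 30.0 | 12.0 | 1.3 |
| south-east | 0.667 | 0.9 | 0 |
| south-east | 2.00 | 0 | 0 |
| south-east | 4.00 | 1.1 | 0 |
| south-east | 5.00 | 1.7 | 0.2 |
| south-east | 8.00 | 3.3 | 1.2 |
| south-east | 10.0 | 4.6 | 0.8 |

(each reading ± 0.5 percentage points)

- reactions considered so far: starting material + partner -> open intermediate; open intermediate <-> target; open intermediate + capture agent -> trapped intermediate
- percentages count the whole charge, also what has not yet gone in

- which of the two ends with the higher amount of open intermediate, in percent of the starting material charged ("neither" if they lie within 2 percentage points) (gamma / zeta / neither)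
- open intermediate at the end, in percent of the starting material charged, gamma
- open intermediate at the end, in percent of the starting material charged, zeta

The converter argues from the first step. The forecast's reckoning has about 86% reacted in gamma and 22% in zeta. Open intermediate is the first thing formed, so the hotter gamma, charged at the start, should hold more of it.

The drainer asks how long open intermediate stays. Call I the open intermediate and P the target at a reading taken at time t, and let τ be the drain time, the lifetime of open intermediate against forming target. Under the steady feed I rises about as the square of time, so its time integral is I t/3. Target is that integral over τ, which gives τ = I t/(3P).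

The last south reading gives 92.3 min at 70 °C, and the last south-east reading gives 19.2 min at 92 °C. Target readings are small, so these carry about 38.5% and 62.5% of scatter.

The drain number N, the run time over τ, counts the lifetimes that fit into a run. Since τ shortened on heating, zeta at 60 °C should have a τ beyond the south value, which is itself longer than zeta's run, so N stays below 0.542. Gamma at 100 °C should have a τ under the south-east value, which is shorter than its run, so N exceeds 2.61. So in zeta target should take little of what has reacted, while in gamma target has time to form. N counts that one step, forward, so for hot gamma the drainer adds trapping as a further loss, at a rate these readings do not give.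

The forecast sides with the drainer: zeta higher, 8% in gamma and 19% in zeta, since in gamma “Open intermediate therefore drains to a low level”.

The simulation gives 9.48% in gamma and 16.6% in zeta, so zeta ends higher.

    starting material + partner → open intermediate (k = 0.00150 /M/s, Ea = 75.0 kJ/mol)
    open intermediate ⇌ target (K = 3.10, k = 5.10 × 10⁻⁵ /s, Ea = 102 kJ/mol, ΔH = −35.0 kJ/mol)
    open intermediate + capture agent → trapped intermediate (k = 9.80 × 10⁻⁴ /M/s, Ea = 57.0 kJ/mol)
    (constants at 60 °C)

Open intermediate is 10.2% of what reacted in gamma, with N read above 2.61, and 85.8% in zeta, with N read below 0.542. In gamma the step N counts runs back, its relaxation half-life, both ways together, being 1.94 min, short against the run, and gamma ends with 8.67% target beside 75.2% trapped intermediate. With trapping taken out, gamma stands at 52.1%, above zeta. The converter's view holds there, and at 25.0 min, when gamma has 17.7%, above zeta's 5.17%. The neighbour of gamma charged with 0.440 equiv of partner runs at gamma's temperature, so its N is read the same, and 3.05% of its 43.7% reacted stays open, a share of 6.98%.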